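**Plan**
1. Numbering as in drimanes: ring A = C1–C5 and C10, ring B = C5–C10, C11 = benzylic CH2 on C9, C1′–C4′ = side chain on C4. Retrosynthesis first cuts the two O-methyl groups, then the side chain at C2′–C3′ (alkyl–alkenyl coupling) and C1′=C2′ (methylenation), leaving a formyl group on C4.
2. Ring A is cut at C3–C4. The quaternary C4 carries the one-carbon branch C1′ next to the ring CH2 C3, which is the footprint of a 1,2-shift of C3 from C1′ to C4 in a cycloheptene oxide (C1′–O–C4).
3. The arylmethyl arm is cut at C11–aryl and C9=C11, the seven-membered ring at C1′=C4 (metathesis), and C10 at its two alkyl bonds. This leads back to (R)-carvone 1, whose ring is ring B and whose isopropenyl carbon and methyl become C4 and the C4 methyl.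
4. Forward order: ring B (from carvone) → C10 quaternary centre → seven-membered ring → β-epoxide → C9 arylmethyl arm → contraction to ring A → side chain → deprotection.
5. Stereochemistry: C5 from carvone; C10 by alkylation anti to isopropenyl; C9 by hydroboration anti to the angular methyl; C4 by anti migration in the β-epoxide, which is set by a bromohydrin closure.

Key step: step 7

Remark: the target is read as 4α-methyl, 4β-(4-methylpent-3-enyl) (axial, cis to the angular methyl), 5α-H, 9β-arylmethyl, 10β-methyl. In the seven-membered precursors C1′ is the ring atom between C3 and C4.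

**Step 1**
Reactants: 1 (R)-(−)-carvone; 2 iodomethane
Product: 3 6-methylcarvone (C6 epimer mixture)
Conditions: LiN(iPr)2, THF, −78 °C; then MeI, −78 → 0 °C
Reagents that add atoms: iodomethane, CI
Why: Kinetic deprotonation at the α′-CH2 and C-methylation of the cross-conjugated lithium dienolate (enolate alkylation) is standard for carvone; the new centre forms as an epimer mixture, which does not matter because it is made planar again in step 2.

**Step 2**
Reactants: 3 6-methylcarvone; 4 5-iodopent-1-ene
Product: 5 6-methyl-6-(pent-4-en-1-yl)carvone (pentenyl trans to isopropenyl)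
Conditions: LiN(iPr)2, THF, −78 °C; then 5-iodopent-1-ene, DMPU, −78 → 0 °C
Reagents that add atoms: 5-iodopent-1-ene, C=CCCCI
Why: Enolate alkylation at the now fully substituted α′-carbon: the iodide should approach the enolate face anti to the neighbouring isopropenyl group, so the pentenyl chain ends trans and the methyl cis to isopropenyl, which is the C10 configuration of the target (1,2-induction from the carvone stereocentre).

**Step 3**
Reactants: 5 6-methyl-6-(pent-4-en-1-yl)carvone
Product: 6 trans-fused bicyclic dienone (cycloheptene ring C1, C2, C3, C1′, C4, C5, C10 on the enone ring B; C1′=C4 bearing the C4 methyl)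
Conditions: second-generation Grubbs catalyst RuCl2(=CHPh)(H2IMes)(PCy3) (5 mol %), CH2Cl2 (high dilution), 40 °C
Reagents that add atoms: none
Why: Ring-closing olefin metathesis between the monosubstituted chain alkene and the 1,1-disubstituted isopropenyl group, held trans on adjacent ring carbons, should close the trans-fused cycloheptene with a trisubstituted C1′=C4 double bond and loss of ethene, the electron-poor enone alkene staying out; no stereocentre is formed.

**Step 4**
Reactants: 6 trans-fused bicyclic dienone
Product: 8 β-epoxy enone (1′β,4β-epoxide), via bromohydrin 7 (not isolated)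
Conditions: NBS, THF/H2O, 0 °C; then K2CO3, MeOH, 0 °C → rt
Reagents that add atoms: water, O
Why: Halohydrin route to an epoxide: Br+ should add to the electron-rich cycloheptene (the enone alkene is inert) on the open α face, away from the angular methyl and the fold of the seven-membered ring, water opens the bromonium ion anti at the tertiary C4 from the β face, and the C4 alkoxide then displaces the 1′α-bromide with inversion, so the oxygen ends on the β face of both carbons, opposite to what a peracid would give.

**Step 5**
Reactants: 8 β-epoxy enone; 9 methyltriphenylphosphonium bromide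
Product: 10 β-epoxy diene (C9=C11 exocyclic methylene conjugated with C7=C8)
Conditions: Ph3PCH3Br, KOtBu, toluene, 90 °C
Reagents that add atoms: methyltriphenylphosphonium bromide, C[P+](c1ccccc1)(c1ccccc1)c1ccccc1.[Br-]
Why: Wittig methylenation under forcing conditions, known to convert α-quaternary and other hindered ketones, turns the C9 carbonyl (not enolisable toward C10) into the exocyclic methylene of a 1,3-diene; the trisubstituted epoxide does not react with the ylide and no stereocentre is touched.

**Step 6**
Reactants: 10 β-epoxy diene; 11 methyl 3-bromo-4-methoxybenzoate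
Product: 13 β-epoxy arylmethyl compound (9β-[2-methoxy-5-(methoxycarbonyl)benzyl]; 9α-H), via alkylborane 12 (not isolated)
Conditions: 9-BBN-H, THF, 0 °C → rt; then 11, Pd(dppf)Cl2 (5 mol %), aq. K3PO4, DMF, 60 °C
Reagents that add atoms: methyl 3-bromo-4-methoxybenzoate, COC(=O)c1ccc(OC)c(Br)c1
Why: Hydroboration then B-alkyl Suzuki–Miyaura coupling: 9-BBN should add only to the terminal CH2 of the exocyclic alkene (the trisubstituted alkene and the epoxide are far slower) from the α face opposite the axial C10 methyl, giving 9α-H and the equatorial 9β-CH2B, and the primary alkylborane then couples with the aryl bromide with retention of the C9 centre.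

**Step 7**
Reactants: 13 β-epoxy arylmethyl compound
Product: 14 decalin aldehyde (4β-formyl-4α-methyl; ring A formed)
Conditions: MeAl(OAr)2 (Ar = 4-bromo-2,6-di-tert-butylphenyl, MABR; 20 mol %), CH2Cl2, −78 → −20 °C
Reagents that add atoms: none
Why: Lewis-acid-promoted epoxide-to-aldehyde (Meinwald-type semipinacol) rearrangement: the aluminium centre binds the epoxide oxygen, the C4–O bond at the tertiary carbon ionises, and the ring bond C1′–C3 shifts from C1′ to C4 while C1′ becomes the formyl carbon. The closest known reaction type is the ring contraction of 1-methylcycloalkene oxides to 1-methylcycloalkanecarbaldehydes and the stereospecific anti rearrangement of trisubstituted epoxides to quaternary aldehydes under bulky aluminium phenoxides or BF3. No ring is closed by cyclisation: ring A arises from the seven-membered ring by this 1,2-alkyl shift, which forms the C3–C4 bond and expels C1′ from the ring (contraction by one atom). C4 is the only new stereocentre and is controlled by the epoxide configuration, because C3 enters anti to the departing oxygen (inversion at C4), so the β-epoxide gives the β (axial) formyl group and the α (equatorial) methyl, while C5, C9 and C10 are untouched. The step needs the ring-bond shift to beat hydride shift from C1′ and proton loss to allylic alcohols; the bulky aluminium phenoxide is known to favour alkyl over hydride shift, and the low temperature and the ring-held geometry should keep the tertiary cation from losing the C4 information or engaging the C7=C8 bond.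

**Step 8**
Reactants: 14 decalin aldehyde; 9 methyltriphenylphosphonium bromide
Product: 15 4β-vinyl decalin
Conditions: Ph3PCH3Br, NaN(SiMe3)2, THF, 0 °C → rt
Reagents that add atoms: methyltriphenylphosphonium bromide, C[P+](c1ccccc1)(c1ccccc1)c1ccccc1.[Br-]
Why: Wittig methylenation of the neopentyl aldehyde, which has no α-hydrogen and so cannot epimerise, should be much faster than attack of the ylide on the benzoate ester; the C4 centre is untouched.

**Step 9**
Reactants: 15 4β-vinyl decalin; 16 1-bromo-2-methylprop-1-ene
Product: 18 jaspic acid methyl ether methyl ester, via alkylborane 17 (not isolated)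
Conditions: 9-BBN-H, THF, rt → 50 °C; then 16, Pd(dppf)Cl2 (5 mol %), AsPh3, aq. K3PO4, DMF, 50 °C
Reagents that add atoms: 1-bromo-2-methylprop-1-ene, CC(C)=CBr
Why: Hydroboration then B-alkyl Suzuki–Miyaura coupling with an alkenyl bromide: 9-BBN should take the monosubstituted vinyl group in preference to the trisubstituted C7=C8 bond and leave the ester alone, and coupling of the primary borane with 1-bromo-2-methylprop-1-ene installs the trisubstituted terminal alkene, in which no geometry has to be controlled.

**Step 10**
Reactants: 18 jaspic acid methyl ether methyl ester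
Product: 19 jaspic acid
Conditions: NaSEt (excess), DMF, 130 °C; then aq. HCl
Reagents that add atoms: none
Why: Nucleophilic (SN2) demethylation by thiolate cleaves both the methyl ester and the aryl methyl ether (the latter activated by the para carboxyl group) under non-acidic conditions that should leave the two trisubstituted alkenes and all stereocentres alone.

**Compound list**
1 | (R)-(−)-carvone | CC(=C)[C@@H]1CC=C(C)C(=O)C1 | starting material
2 | iodomethane | CI | starting material
3 | 6-methylcarvone (C6 epimer mixture) | CC(=C)[C@@H]1CC=C(C)C(=O)C1C | intermediate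
4 | 5-iodopent-1-ene | C=CCCCI | starting material
5 | 6-methyl-6-(pent-4-en-1-yl)carvone, pentenyl trans to isopropenyl | C=CCCC[C@]1(C)C(=O)C(C)=CC[C@H]1C(C)=C | intermediate
6 | trans-fused bicyclic dienone (cycloheptene with C1′=C4 fused to ring B enone; 10β-methyl, 5α-H) | CC1=CCCC[C@]2(C)C(=O)C(C)=CC[C@@H]12 | intermediate
7 | bromohydrin (4β-hydroxy, 1′α-bromo; not isolated) | C[C@]1(O)[C@H](Br)CCC[C@]2(C)C(=O)C(C)=CC[C@@H]12 | intermediate
8 | β-epoxy enone (1′β,4β-epoxide) | C[C@]12O[C@H]1CCC[C@]3(C)C(=O)C(C)=CC[C@@H]23 | intermediate
9 | methyltriphenylphosphonium bromide | C[P+](c1ccccc1)(c1ccccc1)c1ccccc1.[Br-] | starting material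
10 | β-epoxy diene (C9 exocyclic methylene) | C[C@]12O[C@H]1CCC[C@]3(C)C(=C)C(C)=CC[C@@H]23 | intermediate
11 | methyl 3-bromo-4-methoxybenzoate | COC(=O)c1ccc(OC)c(Br)c1 | starting material
12 | B-alkyl-9-BBN at C11 (9α-H; not isolated) | C[C@]12O[C@H]1CCC[C@]3(C)[C@@H](CB4C5CCCC4CCC5)C(C)=CC[C@@H]23 | intermediate
13 | β-epoxy arylmethyl compound (9β-[2-methoxy-5-(methoxycarbonyl)benzyl]) | C[C@]12O[C@H]1CCC[C@]3(C)[C@@H](Cc4cc(C(=O)OC)ccc4OC)C(C)=CC[C@@H]23 | intermediate
14 | decalin aldehyde (4β-formyl, 4α-methyl) | O=C[C@@]1(C)CCC[C@]2(C)[C@@H](Cc3cc(C(=O)OC)ccc3OC)C(C)=CC[C@@H]12 | intermediate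
15 | 4β-vinyl decalin | C=C[C@@]1(C)CCC[C@]2(C)[C@@H](Cc3cc(C(=O)OC)ccc3OC)C(C)=CC[C@@H]12 | intermediate
16 | 1-bromo-2-methylprop-1-ene | CC(C)=CBr | starting material
17 | B-alkyl-9-BBN at C2′ (not isolated) | C(C[C@@]1(C)CCC[C@]2(C)[C@@H](Cc3cc(C(=O)OC)ccc3OC)C(C)=CC[C@@H]12)B4C5CCCC4CCC5 | intermediate
18 | jaspic acid methyl ether methyl ester | CC(C)=CCC[C@@]1(C)CCC[C@]2(C)[C@@H](Cc3cc(C(=O)OC)ccc3OC)C(C)=CC[C@@H]12 | intermediate
19 | jaspic acid | CC(C)=CCC[C@@]1(C)CCC[C@]2(C)[C@@H](Cc3cc(C(=O)O)ccc3O)C(C)=CC[C@@H]12 | target

**Step count and risks**
Total steps: 10. Longest linear sequence: 10 steps from (R)-carvone 1.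

Steps most likely to fail:

1. Step 4. What may go wrong: poor facial selectivity in bromonium formation or opening, so that part of the epoxide oxygen ends on the α face and the later shift would place the formyl group on the wrong face of C4. The fallback sets out from 6 and comes back at 8. Compound 6 is epoxidised directly with mCPBA, which should attack the open α face, to give the α-epoxy enone F1. Dilute HClO4 in aqueous THF hydrolyses it, water entering at the tertiary C4 with inversion, to the trans-diol F2 (4β-OH, 1′α-OH). The secondary hydroxyl is mesylated selectively (MsCl, pyridine) to the hydroxy mesylate F3, and K2CO3 in MeOH closes the β-epoxide 8 with inversion at C1′. The face of the oxygen then rests on two SN2 inversions of a peracid epoxide instead of on the bromonium ion.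

2. Step 7. What may go wrong: hydride shift from C1′ (a ring-retained cycloheptanone), proton loss to allylic alcohols, or capture of the Lewis acid by the ester, in place of the ring-bond shift. The fallback sets out from 6 and comes back at 14. It uses the α-epoxy enone F1 (from 6 with mCPBA, as above), which is methylenated as in step 5 to the α-epoxy diene F4. Hydroboration and coupling with 11 as in step 6, through the alkylborane F5 (not isolated), give the α-epoxy arylmethyl compound F6. Heating F6 with MgBr2·OEt2 in toluene/Et2O should open the epoxide with bromide at the tertiary C4 with inversion, giving the trans-bromohydrin F7 as its bromomagnesium alkoxide (4β-Br, 1′α-O). In F7 the ring bond C1′–C3, but never the hydrogen on C1′, can stand anti to the C–Br bond, and loss of bromide with a second inversion at C4 contracts the ring to 14 (halohydrin-salt semipinacol ring contraction). The approach changes from a direct cationic shift on the β-epoxide to a double-inversion shift on the α-epoxide in which hydride migration is stereoelectronically disfavoured.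

3. Step 2. What may go wrong: slow C-alkylation of the hindered, fully substituted enolate by an unactivated primary iodide, so that O-alkylation, proton exchange and elimination from 4 take over. The fallback sets out from 3 and comes back at 5. The enolate of 3 is alkylated with the far more reactive allyl bromide (same anti approach) to 6-allyl-6-methylcarvone F8. The monosubstituted allyl terminus is hydroborated with disiamylborane, which discriminates against the 1,1-disubstituted isopropenyl group, to the alkyl(disiamyl)borane F9 (not isolated). Coupling of F9 with vinyl bromide (Pd(dppf)Cl2, aq. K3PO4, THF) completes the pentenyl chain of 5.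

**Further compounds**
F1 | step 4 | α-epoxy enone (1′α,4α-epoxide of 6) | C[C@@]12O[C@@H]1CCC[C@]3(C)C(=O)C(C)=CC[C@@H]23
F2 | step 4 | trans-diol (4β-OH, 1′α-OH) | C[C@]1(O)[C@H](O)CCC[C@]2(C)C(=O)C(C)=CC[C@@H]12
F3 | step 4 | hydroxy mesylate (4β-OH, 1′α-OMs) | C[C@]1(O)[C@H](OS(C)(=O)=O)CCC[C@]2(C)C(=O)C(C)=CC[C@@H]12
F4 | step 7 | α-epoxy diene (C9 exocyclic methylene) | C[C@@]12O[C@@H]1CCC[C@]3(C)C(=C)C(C)=CC[C@@H]23
F5 | step 7 | B-alkyl-9-BBN of the α-epoxide series (not isolated) | C[C@@]12O[C@@H]1CCC[C@]3(C)[C@@H](CB4C5CCCC4CCC5)C(C)=CC[C@@H]23
F6 | step 7 | α-epoxy arylmethyl compound | C[C@@]12O[C@@H]1CCC[C@]3(C)[C@@H](Cc4cc(C(=O)OC)ccc4OC)C(C)=CC[C@@H]23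
F7 | step 7 | trans-bromohydrin (4β-Br, 1′α-OH; present as its bromomagnesium alkoxide, not isolated) | C[C@]1(Br)[C@H](O)CCC[C@]2(C)[C@@H](Cc3cc(C(=O)OC)ccc3OC)C(C)=CC[C@@H]12
F8 | step 2 | 6-allyl-6-methylcarvone (allyl trans to isopropenyl) | C=CC[C@]1(C)C(=O)C(C)=CC[C@H]1C(C)=C
F9 | step 2 | alkyl(disiamyl)borane (not isolated) | CC(C)C(C)B(CCC[C@]1(C)C(=O)C(C)=CC[C@H]1C(C)=C)C(C)C(C)C
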